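Remark on the chemistry: target numbering is used for all intermediates (C1 carries the exocyclic C7, the diene is C1=C2–C3=C4, O5 sits on C5 and O6 on C6). Compound 1 is drawn open-chain although it exists as cyclic hemiacetals.

## Structural features

The target is a single six-membered carbocycle, a cyclohexa-1,3-diene (C1=C2–C3=C4) whose C1 carries a benzoyloxymethyl group (C7–O7). The two sp3 ring carbons C5 and C6 are adjacent stereocentres, both R, with their oxygens trans. O5 is benzoylated, whereas O6 is a free hydroxyl wedged between C5 and the substituted C1, so the vicinal secondary oxygens O5 and O6 must be told apart. The compound is a dihydroarene: loss of either ring oxygen together with a neighbouring hydrogen gives a benzene ring, so acid, strong base and heat are threats once the diene exists, and the trans hydroxy benzoate can in addition shift its acyl group from O5 to O6 under basic conditions. The seven-carbon skeleton is simple; the difficulty is to combine two contiguous stereocentres, a conjugated diene and a two-to-one acylation pattern on a ring that is always one elimination away from aromaticity. The key step exploits the fact that C6 is a carbinol carbon bonded to C1, which becomes the α-carbon of an α,β-unsaturated carbonyl unit when C7 is raised to the ester level; this is the pattern of a Morita–Baylis–Hillman adduct and marks C1–C6 as the bond to form. A second latent element is C3=C4 next to O5: a cis-acetonide across O4/O5 on an enoate with a C3 methylene hides both the alkene and the O5 hydroxyl until the stereocentres are secure.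

## Logic of the disconnections

13 ⇒ 12. The O6–H bond is exchanged for an O6–Si bond. A removable group on O6 is the only reliable way to keep it distinct while O5 and O7 are acylated. The forward step must cleave silicon from oxygen without moving the O5 acyl group and without acid strong enough to aromatise the ring.

12 ⇒ 10 + 11. The two acyl C–O bonds at O5 and O7 are cut. Both benzoates then come from two equivalents of one reagent in one operation. The forward step only requires that O6 stays blocked.

10 ⇒ 9. C7 is returned to the ester oxidation level. This makes C1=C2–C7=O an enoate again, which the two earlier disconnections need. The forward reduction must be a clean 1,2-reduction of a dienoate in the presence of a silyl ether.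

9 ⇒ 8. The C3=C4 alkene and the free O5 are traced back to a C3 methylene and a C4–O4 bond, with O4 and O5 joined in an isopropylidene ketal. The diene, and with it the aromatisation risk, disappears from every earlier intermediate, and O5 is now distinguished from O6 by construction. The forward step must remove a C3 hydrogen and expel O4 in preference to O6, and must not let the silyl group move to the new O5 alkoxide.

8 ⇒ 7. The O6–Si bond is cut. The free C6 carbinol next to the ester-bearing C1 exposes the Morita–Baylis–Hillman pattern.

7 ⇒ 5. The C1–C6 bond is cut. The carbocycle opens to an acyclic enoate aldehyde whose only stereocentres, C4 and C5, are those of a pentose. The forward step must close the ring through C1, create C6 with O6 trans to O5, and leave the epimerisable C5 untouched.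

5 ⇒ 4. C6 is returned from aldehyde to primary alcohol, the form in which it can be stored. The oxidation must be non-basic.

4 ⇒ 2 + 3. The C1=C2 bond is cut. C1 and C7 come from a two-carbon phosphorane and C2–C6 from a lactol that acts as a masked aldehyde. Alkene geometry is of no consequence later, but the liberated hydroxyl must not add back to the enoate.

2 ⇒ 1. The two ketal C–O bonds at O4 and O5 are cut. In the pyranose form the future O6 is tied up in the hemiacetal ring, so the ketal can only form on the cis pair O4/O5 and no separate protection of O6 is needed. The forward step requires mild acid and a kinetic ketalising agent.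

## Other disconnections considered

Alternative 1: The cut removes both ring C–O bonds (C5–O and C6–O) in favour of an oxirane and traces the carbocycle to an arene. Birch reduction of benzoic acid A1 and reduction of the carboxyl group would give the symmetric dienyl carbinol A2, in which the alkenes C2=C3 and C5=C6 are enantiotopic. In the forward key step Zr(OtBu)4 (tetravalent zirconium), a chiral bis-hydroxamic acid and cumene hydroperoxide would epoxidise one of these alkenes on the face of the homoallylic hydroxyl, giving the cis-epoxy alcohol A3.

- In its favour: the starting material is very cheap and all seven carbons are present from the outset. The absolute configuration is catalyst-controlled, so either enantiomer is accessible; on this point it is better than the chosen plan, which depends on the less common L-pentose. Trans opening of the oxirane at C5 by benzoate would give the 5-benzoate/6-hydroxyl pattern directly, with no protecting group on O6, which is also better than the chosen plan.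
- Against it: A3 is at the wrong oxidation level. C1 and C4 are sp3 and only C2=C3 is present, so the C1=C2–C3=C4 diene would need a net dehydrogenation (for example bromine addition and double dehydrobromination) on a compound that already carries an allylic ester and a free hydroxyl and aromatises easily. The site of oxirane opening (C5 versus C6) and the degree of enantiotopic-alkene selection on a doubly allylic ring carbinol are open.
- Comparison: on structure the alternative starts with the ring already made, whereas the chosen plan must build it; the chosen plan, however, generates the diene in the correct position as a consequence of its protecting group. On mechanism it uses reagent control where the chosen plan uses chiral-pool and substrate control. On step economy it is about equal (roughly eight to nine operations), with its least predictable steps at the end.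

Alternative 2: The cut is double, C1–C2 and C5–C6, and divides the ring into furan A4 and the Z-configured acetoxyacryloyl imide A5; the furan oxygen becomes O5. In the forward key step Cu(SbF6)2 (divalent copper) with a chiral tert-butyl bis(oxazoline) ligand would catalyse an endo-selective Diels–Alder reaction to the 7-oxanorbornene A6. A later base-induced β-elimination from C1 would break the C2–O bridge bond, creating C1=C2 beside the existing C3=C4 and freeing O5.

- In its favour: two C–C bonds, the ring, both stereocentres and all three oxygenated positions arise in one catalytic asymmetric step. The trans relation of O5 and O6 follows from dienophile geometry and the endo rule, which is more secure than the facial selectivity the chosen plan needs at C6. The diene is produced by a single elimination. On step economy it could be two or three steps shorter, and on all these points it is better.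
- Against it: the β-acyloxy group makes A5 a poor dienophile, and furan cycloadducts revert on warming. The enolate at C1 of A6 has two β-leaving groups, and loss of the C6 acyloxy group competes with bridge opening. The acyl pattern is inverted: O6 arrives acylated although it must end free, and O5 arrives free although it must be benzoylated. Reduction of the C7 imide would not spare ring esters, so protecting-group exchanges on an aromatisable dienol would be required.
- Comparison: the alternative is more convergent and in principle shorter, but it places its chemoselectivity problems on the most fragile intermediates. The chosen plan is longer and linear, but each step after the ring closure is of a well-understood type and the diene appears only four steps from the end.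

Alternative 3: The cut is the ring bond C2–C3, remote from the stereocentres. 2-Deoxy-D-glucose A7 would be converted in several steps into the enol ether A8, with O5 already benzoylated and O6 already silylated. In the forward key step catalytic Hg(O2CCF3)2 (divalent mercury) in aqueous acetone would hydrate the enol ether; the pyranoside would open and the resulting mercury enolate would add to the liberated aldehyde, closing the carbocycle to the hydroxy ketone A9.

- In its favour: both stereocentres and their trans relation are taken directly from the sugar, so no diastereoselection is needed at C5 or C6, which is better than the chosen plan. O5 and O6 are differentiated before the ring is made, which is also better. The ring closure is a robust, well-understood reaction, and the new carbinol at C3 is removed later, so its configuration is irrelevant.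
- Against it: C7 is absent. The C1 ketone would have to be converted into the C1=C2–C3=C4 diene with a carbon substituent: dehydration across C2–C3, O-sulfonylation of the extended enolate, a Pd(PPh3)4-catalysed (zerovalent palladium) one-carbon coupling, and adjustment of the oxidation level. Each enolisation of the C1 ketone places the C5 benzoate β to an enolate carbon (C6) and invites its elimination. The preparation of A8 itself needs about five steps, and a toxic mercury salt is used.
- Comparison: on structure it forms a bond far from the stereocentres, whereas the chosen plan forms the bond next to the new stereocentre, which is riskier but more direct. On mechanism both are intramolecular aldol closures of sugar-derived carbonyl compounds. On step economy the chosen plan is clearly shorter (nine steps against about thirteen), because its olefination reagent brings C7 in at the correct position and oxidation level.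

Key step: step 4

## Route

Step 1
Reactants: 1 2-deoxy-L-ribose
Product: 2 2-deoxy-3,4-O-isopropylidene-L-erythro-pentopyranose (cis-fused acetonide lactol; anomeric mixture)
Conditions: 2-methoxypropene, PPTS (cat.), EtOAc, 0 °C → rt
Reagents that add atoms: 2-methoxypropene, COC(C)=C
Why: Acid-catalysed transketalisation with an enol ether; in the pyranose form the primary oxygen (future O6) is held in the hemiacetal ring, so the only pair able to form a five-membered ketal is the cis-diol that becomes O4/O5, and no stereocentre is created or disturbed.

Step 2
Reactants: 2 2-deoxy-3,4-O-isopropylidene-L-erythro-pentopyranose; 3 methyl (triphenylphosphoranylidene)acetate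
Product: 4 methyl (E)-4-[(4R,5S)-5-(hydroxymethyl)-2,2-dimethyl-1,3-dioxolan-4-yl]but-2-enoate
Conditions: PhCO2H (cat.), THF, 65 °C
Reagents that add atoms: none
Why: Wittig olefination of the lactol through its open-chain aldehyde with a stabilised ylide, which should favour the E-enoate (the geometry is lost in step 4 in any case); the trace of benzoic acid speeds lactol opening and keeps the medium non-basic, so the freed primary hydroxyl should not add back to the enoate.

Step 3
Reactants: 4 methyl (E)-4-[(4R,5S)-5-(hydroxymethyl)-2,2-dimethyl-1,3-dioxolan-4-yl]but-2-enoate
Product: 5 methyl (E)-4-[(4R,5R)-5-formyl-2,2-dimethyl-1,3-dioxolan-4-yl]but-2-enoate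
Conditions: Dess–Martin periodinane, pyridine, CH2Cl2, 0 °C → rt; used crude at once
Reagents that add atoms: none
Why: Dess–Martin oxidation of the primary alcohol under buffered, essentially neutral conditions, which should leave the epimerisable α-alkoxy centre C5, the acetonide and the enoate intact; the descriptor at the aldehyde-bearing carbon changes from S to R only because the substituent priorities change.

Step 4
Reactants: 5 methyl (E)-4-[(4R,5R)-5-formyl-2,2-dimethyl-1,3-dioxolan-4-yl]but-2-enoate
Product: 7 methyl (3aS,4R,7aR)-4-hydroxy-2,2-dimethyl-3a,4,7,7a-tetrahydro-1,3-benzodioxole-5-carboxylate, via phosphonium alkoxide aldol adduct 6 (not isolated)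
Conditions: PMe3 (0.5 equiv, 1.0 M in THF), t-AmOH (0.03 M), rt
Reagents that add atoms: none
Why: Intramolecular Morita–Baylis–Hillman reaction: PMe3 adds in conjugate fashion to C2 of the enoate, and the phosphonium ester enolate attacks the C6 aldehyde through its α-carbon C1 to give alkoxide 6; proton transfer from C1 to oxygen, relayed by the tertiary alcohol solvent, and E1cB loss of PMe3 then restore C1=C2. The closest known reaction type is the phosphine-catalysed cyclisation of ω-formyl α,β-unsaturated esters and thioesters to 2-(alkoxycarbonyl)cycloalk-2-enols, which has been applied to carbohydrate-derived substrates. The one ring closed is the six-membered carbocycle, by a 6-(enolexo)-exo-trig aldol addition. The one new stereocentre, C6, is controlled by the neighbouring C5 held in the cis-dioxolane: in the chair-like transition state the C5–O5 bond lies antiperiplanar to the forming C1–C6 bond and the aldehyde oxygen is pseudo-equatorial, away from the axial O4, which should place O6 trans to O5 (6R). The C1 and C2 centres of 6 are transient and vanish on elimination, so either enoate geometry converges on 7. The step needs attack of phosphorus on the enoate and not on the aldehyde, ring closure in preference to oligomerisation, and retention of configuration at C5; the soft, weakly basic phosphine, the high dilution and the short tether between C2 and C6 serve these needs. Because the aldol addition is reversible before proton transfer, equilibration should reinforce the trans arrangement.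

Step 5
Reactants: 7 methyl (3aS,4R,7aR)-4-hydroxy-2,2-dimethyl-3a,4,7,7a-tetrahydro-1,3-benzodioxole-5-carboxylate
Product: 8 methyl (3aR,4R,7aR)-4-[(tert-butyldimethylsilyl)oxy]-2,2-dimethyl-3a,4,7,7a-tetrahydro-1,3-benzodioxole-5-carboxylate
Conditions: TBSOTf, 2,6-lutidine, CH2Cl2, −78 → 0 °C
Reagents that add atoms: tert-butyldimethylsilyl trifluoromethanesulfonate (TBSOTf), CC(C)(C)[Si](C)(C)OS(=O)(=O)C(F)(F)F
Why: Silyl ether formation with a silyl triflate and a hindered pyridine base, suited to the crowded secondary allylic hydroxyl; it marks O6 for the rest of the route, and the geometry is unchanged (only the descriptor at C3a changes, through priorities).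

Step 6
Reactants: 8 methyl (3aR,4R,7aR)-4-[(tert-butyldimethylsilyl)oxy]-2,2-dimethyl-3a,4,7,7a-tetrahydro-1,3-benzodioxole-5-carboxylate
Product: 9 methyl (5R,6R)-6-[(tert-butyldimethylsilyl)oxy]-5-hydroxycyclohexa-1,3-diene-1-carboxylate
Conditions: KOtBu (1.1 equiv), THF, −78 → −40 °C; AcOH quench at −78 °C
Reagents that add atoms: none
Why: E1cB 1,4-elimination (vinylogous β-elimination) of a δ-alkoxy enoate: KOtBu removes a γ-hydrogen at C3, the extended enolate expels O4 to give C3=C4, and the hemiketal alkoxide loses acetone to leave the C5 alkoxide, whose charge opposes a second deprotonation and so guards against aromatisation; C5 and C6 are not touched.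

Step 7
Reactants: 9 methyl (5R,6R)-6-[(tert-butyldimethylsilyl)oxy]-5-hydroxycyclohexa-1,3-diene-1-carboxylate
Product: 10 (1R,6R)-6-[(tert-butyldimethylsilyl)oxy]-5-(hydroxymethyl)cyclohexa-2,4-dien-1-ol
Conditions: iBu2AlH (3.5 equiv), CH2Cl2, −78 °C; aq. potassium sodium tartrate
Reagents that add atoms: none
Why: 1,2-Reduction of a conjugated ester to the allylic alcohol by iBu2AlH at low temperature; the first equivalent is consumed by the free hydroxyl, and the silyl ether and the diene should be inert.

Step 8
Reactants: 10 (1R,6R)-6-[(tert-butyldimethylsilyl)oxy]-5-(hydroxymethyl)cyclohexa-2,4-dien-1-ol; 11 benzoyl chloride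
Product: 12 [(5R,6R)-5-(benzoyloxy)-6-[(tert-butyldimethylsilyl)oxy]cyclohexa-1,3-dien-1-yl]methyl benzoate
Conditions: 11 (2.4 equiv in all), pyridine, DMAP (cat.), CH2Cl2, 0 °C
Reagents that add atoms: benzoyl chloride (second equivalent of 11), O=C(Cl)c1ccccc1
Why: Double O-acylation of the primary allylic and the secondary hydroxyl with an acid chloride under nucleophilic catalysis, one molecule of 11 being consumed at each oxygen; O6 is blocked, so only O5 and O7 can react, and no stereocentre is involved.

Step 9
Reactants: 12 [(5R,6R)-5-(benzoyloxy)-6-[(tert-butyldimethylsilyl)oxy]cyclohexa-1,3-dien-1-yl]methyl benzoate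
Product: 13 [(5R,6R)-5-(benzoyloxy)-6-hydroxycyclohexa-1,3-dien-1-yl]methyl benzoate
Conditions: HF·pyridine, pyridine, THF, 0 °C → rt
Reagents that add atoms: none
Why: Fluoride-driven cleavage of the Si–O bond in a pyridine-buffered, weakly acidic medium, chosen because the O5 to O6 acyl shift is base-promoted and the dienol does not tolerate strong acid; the stereocentres are not involved.

## Compound list

1 | 2-deoxy-L-ribose (2-deoxy-L-erythro-pentose; drawn open-chain) | C(C=O)[C@H]([C@H](CO)O)O | starting material
2 | 2-deoxy-3,4-O-isopropylidene-L-erythro-pentopyranose (anomeric mixture) | OC1C[C@H]2OC(C)(C)O[C@H]2CO1 | intermediate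
3 | methyl (triphenylphosphoranylidene)acetate | COC(=O)C=P(c1ccccc1)(c1ccccc1)c1ccccc1 | starting material
4 | methyl (E)-4-[(4R,5S)-5-(hydroxymethyl)-2,2-dimethyl-1,3-dioxolan-4-yl]but-2-enoate | COC(=O)/C=C/C[C@H]1OC(C)(C)O[C@H]1CO | intermediate
5 | methyl (E)-4-[(4R,5R)-5-formyl-2,2-dimethyl-1,3-dioxolan-4-yl]but-2-enoate | COC(=O)/C=C/C[C@H]1OC(C)(C)O[C@H]1C=O | intermediate
6 | methyl 6-oxido-4,5-(isopropylidenedioxy)-2-(trimethylphosphonio)cyclohexane-1-carboxylate (target numbering; zwitterion formed in the flask and not isolated; C4, C5 and C6 as in 7, C1 and C2 transient and unassigned) | COC(=O)C1C([P+](C)(C)C)C[C@H]2OC(C)(C)O[C@H]2[C@@H]1[O-] | intermediate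
7 | methyl (3aS,4R,7aR)-4-hydroxy-2,2-dimethyl-3a,4,7,7a-tetrahydro-1,3-benzodioxole-5-carboxylate | COC(=O)C1=CC[C@H]2OC(C)(C)O[C@H]2[C@@H]1O | intermediate
8 | methyl (3aR,4R,7aR)-4-[(tert-butyldimethylsilyl)oxy]-2,2-dimethyl-3a,4,7,7a-tetrahydro-1,3-benzodioxole-5-carboxylate | COC(=O)C1=CC[C@H]2OC(C)(C)O[C@H]2[C@@H]1O[Si](C)(C)C(C)(C)C | intermediate
9 | methyl (5R,6R)-6-[(tert-butyldimethylsilyl)oxy]-5-hydroxycyclohexa-1,3-diene-1-carboxylate | COC(=O)C1=CC=C[C@@H](O)[C@@H]1O[Si](C)(C)C(C)(C)C | intermediate
10 | (1R,6R)-6-[(tert-butyldimethylsilyl)oxy]-5-(hydroxymethyl)cyclohexa-2,4-dien-1-ol | OCC1=CC=C[C@@H](O)[C@@H]1O[Si](C)(C)C(C)(C)C | intermediate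
11 | benzoyl chloride | O=C(Cl)c1ccccc1 | starting material
12 | [(5R,6R)-5-(benzoyloxy)-6-[(tert-butyldimethylsilyl)oxy]cyclohexa-1,3-dien-1-yl]methyl benzoate | O=C(OCC1=CC=C[C@@H](OC(=O)c2ccccc2)[C@@H]1O[Si](C)(C)C(C)(C)C)c1ccccc1 | intermediate
13 | [(5R,6R)-5-(benzoyloxy)-6-hydroxycyclohexa-1,3-dien-1-yl]methyl benzoate (CNP0113836.1) | O=C(OCC1=CC=C[C@@H](OC(=O)c2ccccc2)[C@@H]1O)c1ccccc1 | target

## Step count and least certain steps

Total step count: 9. Longest linear sequence: 9 steps (1 to 13); 3 and 11 are commercial and enter in steps 2 and 8.

Step 4 (key step). The most likely failure is slow conjugate addition of the phosphine to a simple enoate, which would leave time for epimerisation at C5 or for intermolecular aldol oligomerisation. A second risk is poor facial selectivity at C6, and a third is proton shift to a C2 ylide followed by Wittig-type closure to a five-membered ring. The fallback replaces the catalytic nucleophile by a stoichiometric sulfur nucleophile and restores the alkene separately. It sets out from 5: Me2AlSPh (from AlMe3 and PhSH) in CH2Cl2 at −78 °C should add thiolate to C2 and close the aluminium enolate onto the aldehyde (tandem Michael–aldol) to give methyl (3aS,4R,7aR)-4-hydroxy-2,2-dimethyl-6-(phenylsulfanyl)hexahydro-1,3-benzodioxole-5-carboxylate F1. Oxidation with mCPBA (2.2 equiv, CH2Cl2, 0 °C) would give the sulfone, methyl (3aS,4R,7aR)-4-hydroxy-2,2-dimethyl-6-(phenylsulfonyl)hexahydro-1,3-benzodioxole-5-carboxylate F2. DBU in CH2Cl2 at room temperature should then remove sulfinate by E1cB from C1, whatever the relative configuration at C1 and C2. The fallback returns to the route at 7.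

Step 6. Three processes may interfere: expulsion of the O6 silyloxy group from the α-terminus of the extended enolate in place of O4, transfer of the silyl group from O6 to the freshly formed O5 alkoxide, and a second elimination leading to an arene. The fallback removes silicon from the end-game altogether. It sets out from 7: KOtBu (2.2 equiv, THF, −78 → −20 °C) first converts O6 into an alkoxide, which can neither leave nor pass on a silyl group, and then opens the acetonide to methyl (5R,6R)-5,6-dihydroxycyclohexa-1,3-diene-1-carboxylate F3. Reduction with iBu2AlH (CH2Cl2, −78 °C) would give (1R,2R)-3-(hydroxymethyl)cyclohexa-3,5-diene-1,2-diol F4. Site-selective dibenzoylation with 11 (2.05 equiv, 2,4,6-collidine, CH2Cl2, −40 °C) would rely on the reactivity order primary O7, then O5, then the doubly flanked O6. The fallback returns to the route at 13.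

Step 9. Cleavage of the hindered silyl ether may be slow, and prolonged exposure could allow acyl shift from O5 to O6 or loss of the O5 benzoate with aromatisation. The fallback moves the desilylation to a stage at which O5 carries no acyl group. It sets out from 10: acylation of the primary hydroxyl alone with 11 (1.05 equiv, pyridine, CH2Cl2, −40 °C) would give [(5R,6R)-6-[(tert-butyldimethylsilyl)oxy]-5-hydroxycyclohexa-1,3-dien-1-yl]methyl benzoate F5. Desilylation with HF·pyridine (or AcOH-buffered Bu4NF) would give [(5R,6R)-5,6-dihydroxycyclohexa-1,3-dien-1-yl]methyl benzoate F6; a vicinal acyl shift is impossible here. A tin-templated monoacylation of the trans-diol (Me2SnCl2 cat., K2CO3, 11 1.0 equiv, THF, rt) should then place the benzoate on the less hindered O5. The fallback returns to the route at 13.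

## Further compounds

F1 | step 4 | methyl (3aS,4R,7aR)-4-hydroxy-2,2-dimethyl-6-(phenylsulfanyl)hexahydro-1,3-benzodioxole-5-carboxylate (ring positions 5 and 6 unassigned) | COC(=O)C1C(Sc2ccccc2)C[C@H]2OC(C)(C)O[C@H]2[C@@H]1O
F2 | step 4 | methyl (3aS,4R,7aR)-4-hydroxy-2,2-dimethyl-6-(phenylsulfonyl)hexahydro-1,3-benzodioxole-5-carboxylate (ring positions 5 and 6 unassigned) | COC(=O)C1C(S(=O)(=O)c2ccccc2)C[C@H]2OC(C)(C)O[C@H]2[C@@H]1O
F3 | step 6 | methyl (5R,6R)-5,6-dihydroxycyclohexa-1,3-diene-1-carboxylate | COC(=O)C1=CC=C[C@@H](O)[C@@H]1O
F4 | step 6 | (1R,2R)-3-(hydroxymethyl)cyclohexa-3,5-diene-1,2-diol | OCC1=CC=C[C@@H](O)[C@@H]1O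
F5 | step 9 | [(5R,6R)-6-[(tert-butyldimethylsilyl)oxy]-5-hydroxycyclohexa-1,3-dien-1-yl]methyl benzoate | O=C(OCC1=CC=C[C@@H](O)[C@@H]1O[Si](C)(C)C(C)(C)C)c1ccccc1
F6 | step 9 | [(5R,6R)-5,6-dihydroxycyclohexa-1,3-dien-1-yl]methyl benzoate | O=C(OCC1=CC=C[C@@H](O)[C@@H]1O)c1ccccc1
A1 | alternative 1 | benzoic acid | O=C(O)c1ccccc1
A2 | alternative 1 | (cyclohexa-2,5-dien-1-yl)methanol | OCC1C=CCC=C1
A3 | alternative 1 | [(1S,5S,6R)-5,6-epoxycyclohex-2-en-1-yl]methanol (target numbering; oxirane cis to CH2OH) | OC[C@@H]1C=CC[C@@H]2O[C@H]12
A4 | alternative 2 | furan | c1ccoc1
A5 | alternative 2 | 3-[(Z)-3-acetoxyprop-2-enoyl]-1,3-oxazolidin-2-one | CC(=O)O/C=C\C(=O)N1CCOC1=O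
A6 | alternative 2 | endo,endo-3-(3-acetoxy-7-oxabicyclo[2.2.1]hept-5-ene-2-carbonyl)-1,3-oxazolidin-2-one | [C@@H]1(C(=O)N3CCOC3=O)[C@@H]2C=C[C@@H](O2)[C@@H]1OC(C)=O
A7 | alternative 3 | 2-deoxy-D-glucose (open-chain form) | O=CC[C@@H](O)[C@H](O)[C@H](O)CO
A8 | alternative 3 | methyl 3-O-benzoyl-4-O-(tert-butyldimethylsilyl)-2,6-dideoxy-D-threo-hex-5-enopyranoside (anomeric configuration immaterial) | COC1C[C@@H](OC(=O)c2ccccc2)[C@H](O[Si](C)(C)C(C)(C)C)C(=C)O1
A9 | alternative 3 | 5-benzoyloxy-6-(tert-butyldimethylsilyloxy)-3-hydroxycyclohexanone (target numbering; trans at C5/C6; C3 epimers) | O=C1CC(O)C[C@@H](OC(=O)c2ccccc2)[C@@H]1O[Si](C)(C)C(C)(C)C
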